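**Strategy.** Everything rests on the bond between the exocyclic-methylene carbon on the epoxycyclohexane ring and the adjacent side-chain carbinol carbon (the CH–O-angelate). This C(=CH2)–CH(O) unit is read as an oxidised α-substituted allylboronate. A (+)-sparteine-controlled α-lithiated homoprenyl triisopropylbenzoate is captured by a ring-bearing alkenyl pinacol boronate, and 1,2-metalate rearrangement joins both fragments while fixing the carbinol configuration under reagent control; oxidation then reveals the alcohol. The boronate comes from (R)-carvone, which supplies the ring carbons and one stereocentre; its all-cis oxygenation is built by α′-hydroxylation, inversion, reduction and directed epoxidation. The side-chain epoxide is added last by Shi epoxidation.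

Key step: step 10

Assumption: (+)-sparteine, angelic acid, 2,4,6-triisopropylbenzoic acid (TIB-OH) and the D-fructose-derived Shi ketone are treated as purchasable reagents. Ring positions are named by 7-oxabicyclo[4.1.0]heptane numbering (C-1 = C(Me)–O, C-2 and C-3 = CH–O, C-4 = CH bearing the side chain, C-6 = epoxide CH).

Step 1
Reactants: 1 (R)-carvone
Product: 5 (5S,6S)-6-hydroxy-2-methyl-5-(prop-1-en-2-yl)cyclohex-2-en-1-one (trans-6-hydroxycarvone), via lithium dienolate 2 (not isolated), via trimethylsilyl dienol ether 3 (not isolated), via trans α-silyloxy ketone 4 (not isolated)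
Conditions: LDA, THF, −78 °C; TMSCl; then mCPBA (1.0 equiv), NaHCO3, CH2Cl2, −20 → 0 °C; then 1 M HCl, THF
Reagents that add atoms: mCPBA (3-chloroperoxybenzoic acid), O=C(OO)c1cccc(Cl)c1
Why: Rubottom oxidation, in which kinetic α′-deprotonation at C6, silylation and epoxidation of the electron-rich silyl enol ether on the face anti to the adjacent isopropenyl group should give the trans (6S) α-hydroxy ketone.

Step 2
Reactants: 5 trans-6-hydroxycarvone
Product: 6 (1R,6S)-3-methyl-2-oxo-6-(prop-1-en-2-yl)cyclohex-3-en-1-yl benzoate (cis-6-benzoyloxycarvone)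
Conditions: PhCO2H, PPh3, DIAD, THF, 0 °C → rt
Reagents that add atoms: benzoic acid, OC(=O)c1ccccc1
Why: Mitsunobu inversion, in which the equatorial oxyphosphonium group α to the ketone is displaced by benzoate along the axial, carbonyl-assisted trajectory and has no antiperiplanar β-hydrogen for elimination, so the carbinol centre should be inverted to the cis ester.

Step 3
Reactants: 6 cis-6-benzoyloxycarvone
Product: 7 (1R,2S,6S)-3-methyl-6-(prop-1-en-2-yl)cyclohex-3-ene-1,2-diol (both hydroxyls cis to the isopropenyl group)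
Conditions: LiAlH4, Et2O, −78 → 0 °C; Rochelle salt work-up
Reagents that add atoms: none
Why: Hydride 1,2-reduction of the enone with reductive cleavage of the benzoate, in which axial hydride delivery anti to the axial 6-acyloxy group (as in the carvone to cis-carveol reduction) should place the new hydroxyl cis to both neighbours.

Step 4
Reactants: 7 all-cis cyclohexenediol
Product: 8 (1R,2R,3R,4S,6S)-1-methyl-4-(prop-1-en-2-yl)-7-oxabicyclo[4.1.0]heptane-2,3-diol (epoxide oxygen, both hydroxyls and isopropenyl all cis)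
Conditions: VO(acac)2 (cat.), t-BuOOH (1.1 equiv), CH2Cl2, 0 °C → rt
Reagents that add atoms: tert-butyl hydroperoxide, CC(C)(C)OO
Why: Vanadium-catalysed hydroxyl-directed epoxidation, in which the allylic and the homoallylic hydroxyl both lie on the same face and deliver the peroxide syn to the ring trisubstituted alkene, while the slower homoallylic isopropenyl alkene should remain.

Step 5
Reactants: 8 epoxy diol
Product: 9 2,3-bis(triethylsilyl) ether of 8 (ring configuration unchanged)
Conditions: TESCl (3 equiv), imidazole, DMAP (cat.), DMF, rt → 40 °C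
Reagents that add atoms: chlorotriethylsilane, CC[Si](Cl)(CC)CC
Why: Standard silylation of both secondary hydroxyls under non-acidic conditions that spare the epoxide and touch no stereocentre.

Step 6
Reactants: 9 bis-TES ether
Product: 11 1-[2,3-bis(triethylsilyloxy)-1-methyl-7-oxabicyclo[4.1.0]heptan-4-yl]ethan-1-one (ring configuration as in 8), via secondary ozonide 10 (not isolated)
Conditions: O3, CH2Cl2, −78 °C; then PPh3, −78 °C → rt
Reagents that add atoms: ozone, [O-][O+]=O
Why: Ozonolysis with reductive work-up cleaves the only remaining alkene to the methyl ketone without affecting the epoxide or the silyl ethers.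

Step 7
Reactants: 11 methyl ketone
Product: 13 1-[2,3-bis(triethylsilyloxy)-1-methyl-7-oxabicyclo[4.1.0]heptan-4-yl]vinyl trifluoromethanesulfonate (ring configuration as in 8), via potassium enolate 12 (not isolated)
Conditions: KHMDS (1.05 equiv), THF, −78 °C; then Comins' reagent, −78 → −20 °C
Reagents that add atoms: Comins' reagent [N-(5-chloropyridin-2-yl)bis(trifluoromethanesulfonyl)imide], O=S(=O)(N(c1ccc(Cl)cn1)S(=O)(=O)C(F)(F)F)C(F)(F)F
Why: Kinetic enolisation at the unhindered methyl group followed by O-triflation should give the terminal enol triflate without epimerising the ring α-carbon or eliminating the β-silyloxy group.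

Step 8
Reactants: 13 enol triflate
Product: 14 2-{1-[2,3-bis(triethylsilyloxy)-1-methyl-7-oxabicyclo[4.1.0]heptan-4-yl]vinyl}-4,4,5,5-tetramethyl-1,3,2-dioxaborolane (ring configuration as in 8)
Conditions: B2pin2, PdCl2(PPh3)2 (3 mol %), PPh3, KOPh, toluene, 50 °C
Reagents that add atoms: bis(pinacolato)diboron, CC1(C)OB(OC1(C)C)B1OC(C)(C)C(C)(C)O1
Why: Miyaura borylation of an alkenyl triflate replaces C–OTf by C–Bpin at the same carbon under mild base that the epoxide and silyl ethers tolerate.

Step 9
Reactants: 15 4-methylpent-3-en-1-ol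
Product: 16 4-methylpent-3-en-1-yl 2,4,6-triisopropylbenzoate
Conditions: TIB-OH, PPh3, DIAD, THF, 0 °C → rt
Reagents that add atoms: 2,4,6-triisopropylbenzoic acid, CC(C)c1cc(C(C)C)c(C(=O)O)c(C(C)C)c1
Why: Mitsunobu esterification of the primary alcohol installs the hindered benzoate that serves as directing group for α-lithiation and as leaving group in the key step.

Step 10
Reactants: 16 homoprenyl TIB ester (1.5 equiv); 14 alkenyl pinacol boronate
Product: 20 (S)-6-methyl-2-[2,3-bis(triethylsilyloxy)-1-methyl-7-oxabicyclo[4.1.0]heptan-4-yl]hepta-1,5-dien-3-ol (ring configuration as in 8), via lithiated benzoate 17 (not isolated), via boronate complex 18 (not isolated), via allylic boronic ester 19 (not isolated)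
Conditions: s-BuLi (1.4 equiv), (+)-sparteine, Et2O, −78 °C, 5 h; 14, −78 °C, then → rt; then 2 M NaOH, 30 % H2O2, THF, 0 °C
Reagents that add atoms: hydrogen peroxide, OO
Why: s-BuLi/(+)-sparteine removes the pro-R α-hydrogen of 16 to give the configurationally stable (R)-carbenoid 17, which adds to boron of 14 with retention to give ate complex 18; on warming, the alkenyl group migrates from boron to carbon anti to the departing triisopropylbenzoate (inversion), forming the C(sp2)–C(sp3) bond, and H2O2/NaOH oxidises the C–B bond of 19 with retention. The closest known reaction type is lithiation–borylation (1,2-metalate homologation) of an alkenyl boronic ester with a sparteine-ligated lithiated primary benzoate, followed by oxidation of the α-substituted allylboronate. No ring is closed. The new carbinol stereocentre is set by the sparteine enantiomer alone, independently of the ring stereocentres, and should be S as required. The step needs the organolithium to attack boron and not the epoxide or silyl ethers, which the high electrophilicity of the boronate at −78 °C and the absence of carbonyl groups in 14 secure. It also needs migration without a Lewis acid that would open the epoxide, which the good benzoate leaving group and the high migratory aptitude of the alkenyl group secure.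

Step 11
Reactants: 20 bis-TES allylic alcohol
Product: 21 (1R,2R,3R,4S,6S)-4-[(S)-3-hydroxy-6-methylhepta-1,5-dien-2-yl]-1-methyl-7-oxabicyclo[4.1.0]heptane-2,3-diol (triol)
Conditions: TBAF, AcOH (1:1), THF, 0 °C → rt
Reagents that add atoms: none
Why: Buffered fluoride cleaves both triethylsilyl ethers while the epoxide, which cannot undergo Payne rearrangement from the syn hydroxyl, and the allylic alcohol should stay intact.

Step 12
Reactants: 21 triol
Product: 22 bis-angelate: (Z)-2-methylbut-2-enoate esters at the side-chain (S)-carbinol and at the ring C-2 hydroxyl next to the epoxide, with the ring C-3 hydroxyl free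
Conditions: angelic acid (3 equiv), 2,4,6-trichlorobenzoyl chloride, Et3N, toluene, rt, filter; then 21, Et3N, toluene, 75 °C (no DMAP)
Reagents that add atoms: angelic acid [(Z)-2-methylbut-2-enoic acid], C/C=C(/C)C(=O)O
Why: Yamaguchi-type acylation through the trichlorobenzoyl mixed anhydride without a nucleophilic catalyst avoids Z to E isomerisation, and the side-chain allylic hydroxyl and the equatorial ring hydroxyl should react while the axial hydroxyl flanked by two substituted ring carbons is expected to stay free.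

Step 13
Reactants: 22 bis-angelate
Product: 23 target CNP0296086.3
Conditions: D-fructose-derived Shi ketone (3 equiv), Oxone, NaHCO3, Na2EDTA, MeCN–H2O, 0 °C (pH ≈ 8)
Reagents that add atoms: Oxone (potassium peroxymonosulfate), [K+].[O-]S(=O)(=O)OO
Why: Shi asymmetric epoxidation, in which the electrophilic chiral dioxirane reacts only at the electron-rich trisubstituted prenyl alkene and the D-fructose-derived ketone is expected to give the (R)-2,2-dimethyl-3-alkyloxirane, at a near-neutral pH that should prevent angeloyl migration to the neighbouring free hydroxyl.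

**Compound list**

1 | (R)-carvone, (5R)-2-methyl-5-(prop-1-en-2-yl)cyclohex-2-en-1-one | C=C(C)[C@@H]1CC=C(C)C(=O)C1 | starting material
2 | lithium cross-conjugated dienolate of 1 | C=C(C)[C@@H]1CC=C(C)C(O[Li])=C1 | intermediate
3 | (R)-trimethyl{[6-methyl-3-(prop-1-en-2-yl)cyclohexa-1,5-dien-1-yl]oxy}silane | C=C(C)[C@@H]1CC=C(C)C(O[Si](C)(C)C)=C1 | intermediate
4 | (5S,6S)-2-methyl-5-(prop-1-en-2-yl)-6-(trimethylsilyloxy)cyclohex-2-en-1-one (trans) | C=C(C)[C@@H]1CC=C(C)C(=O)[C@H]1O[Si](C)(C)C | intermediate
5 | (5S,6S)-6-hydroxy-2-methyl-5-(prop-1-en-2-yl)cyclohex-2-en-1-one (trans-6-hydroxycarvone) | C=C(C)[C@@H]1CC=C(C)C(=O)[C@H]1O | intermediate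
6 | (1R,6S)-3-methyl-2-oxo-6-(prop-1-en-2-yl)cyclohex-3-en-1-yl benzoate (cis) | C=C(C)[C@@H]1CC=C(C)C(=O)[C@@H]1OC(=O)c1ccccc1 | intermediate
7 | (1R,2S,6S)-3-methyl-6-(prop-1-en-2-yl)cyclohex-3-ene-1,2-diol (all-cis) | C=C(C)[C@@H]1CC=C(C)[C@H](O)[C@@H]1O | intermediate
8 | (1R,2R,3R,4S,6S)-1-methyl-4-(prop-1-en-2-yl)-7-oxabicyclo[4.1.0]heptane-2,3-diol | C=C(C)[C@@H]1C[C@@H]2O[C@]2(C)[C@H](O)[C@@H]1O | intermediate
9 | 2,3-bis(triethylsilyl) ether of 8 | C=C(C)[C@@H]1C[C@@H]2O[C@]2(C)[C@H](O[Si](CC)(CC)CC)[C@@H]1O[Si](CC)(CC)CC | intermediate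
10 | secondary ozonide (3-methyl-1,2,4-trioxolan-3-yl derivative) of 9, mixture at the trioxolane carbon | CC1(OCOO1)[C@@H]1C[C@@H]2O[C@]2(C)[C@H](O[Si](CC)(CC)CC)[C@@H]1O[Si](CC)(CC)CC | intermediate
11 | 1-[2,3-bis(triethylsilyloxy)-1-methyl-7-oxabicyclo[4.1.0]heptan-4-yl]ethan-1-one, ring configuration as 8 | CC(=O)[C@@H]1C[C@@H]2O[C@]2(C)[C@H](O[Si](CC)(CC)CC)[C@@H]1O[Si](CC)(CC)CC | intermediate
12 | potassium enolate of 11 (terminal) | C=C(O[K])[C@@H]1C[C@@H]2O[C@]2(C)[C@H](O[Si](CC)(CC)CC)[C@@H]1O[Si](CC)(CC)CC | intermediate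
13 | 1-[2,3-bis(triethylsilyloxy)-1-methyl-7-oxabicyclo[4.1.0]heptan-4-yl]vinyl triflate, ring configuration as 8 | C=C(OS(=O)(=O)C(F)(F)F)[C@@H]1C[C@@H]2O[C@]2(C)[C@H](O[Si](CC)(CC)CC)[C@@H]1O[Si](CC)(CC)CC | intermediate
14 | pinacol {1-[2,3-bis(triethylsilyloxy)-1-methyl-7-oxabicyclo[4.1.0]heptan-4-yl]vinyl}boronate, ring configuration as 8 | C=C(B1OC(C)(C)C(C)(C)O1)[C@@H]1C[C@@H]2O[C@]2(C)[C@H](O[Si](CC)(CC)CC)[C@@H]1O[Si](CC)(CC)CC | intermediate
15 | 4-methylpent-3-en-1-ol | CC(C)=CCCO | starting material
16 | 4-methylpent-3-en-1-yl 2,4,6-triisopropylbenzoate | CC(C)=CCCOC(=O)c1c(C(C)C)cc(C(C)C)cc1C(C)C | intermediate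
17 | (R)-1-lithio-4-methylpent-3-en-1-yl 2,4,6-triisopropylbenzoate, (+)-sparteine complex | [Li][C@H](CC=C(C)C)OC(=O)c1c(C(C)C)cc(C(C)C)cc1C(C)C | intermediate
18 | lithium boronate (ate) complex of 17 and 14 | [Li+].C=C([C@@H]1C[C@@H]2O[C@]2(C)[C@H](O[Si](CC)(CC)CC)[C@@H]1O[Si](CC)(CC)CC)[B-]3([C@H](CC=C(C)C)OC(=O)c4c(C(C)C)cc(C(C)C)cc4C(C)C)OC(C)(C)C(C)(C)O3 | intermediate
19 | α-substituted allylic pinacol boronate (boron on the future carbinol carbon) | C=C([C@H](CC=C(C)C)B3OC(C)(C)C(C)(C)O3)[C@@H]1C[C@@H]2O[C@]2(C)[C@H](O[Si](CC)(CC)CC)[C@@H]1O[Si](CC)(CC)CC | intermediate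
20 | (S)-6-methyl-2-[2,3-bis(triethylsilyloxy)-1-methyl-7-oxabicyclo[4.1.0]heptan-4-yl]hepta-1,5-dien-3-ol | C=C([C@H](CC=C(C)C)O)[C@@H]1C[C@@H]2O[C@]2(C)[C@H](O[Si](CC)(CC)CC)[C@@H]1O[Si](CC)(CC)CC | intermediate
21 | (1R,2R,3R,4S,6S)-4-[(S)-3-hydroxy-6-methylhepta-1,5-dien-2-yl]-1-methyl-7-oxabicyclo[4.1.0]heptane-2,3-diol | C=C([C@H](CC=C(C)C)O)[C@@H]1C[C@@H]2O[C@]2(C)[C@H](O)[C@@H]1O | intermediate
22 | bis-angelate of 21 at the side-chain carbinol and ring C-2 oxygen, ring C-3 hydroxyl free | C=C([C@H](CC=C(C)C)OC(=O)/C(C)=C\C)[C@@H]1C[C@@H]2O[C@]2(C)[C@H](OC(=O)/C(C)=C\C)[C@@H]1O | intermediate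
23 | CNP0296086.3: 22 with the prenyl alkene converted into the (R)-3,3-dimethyloxirane | C=C([C@H](C[C@H]1OC1(C)C)OC(=O)/C(C)=C\C)[C@@H]1C[C@@H]2O[C@]2(C)[C@H](OC(=O)/C(C)=C\C)[C@@H]1O | target

**Totals.** 13 steps; longest linear sequence 12 steps (steps 1–8 and 10–13).

**Steps most likely to fail**

Step 10. Ate-complex formation at the hindered, α-branched alkenyl boronate may be slow, so the lithiated benzoate could decompose before capture and conversion would be low. The fallback sets out from enol triflate 13 and uses a Nozaki–Hiyama–Kishi coupling. Alcohol 15 is oxidised with Dess–Martin periodinane to 4-methylpent-3-enal F1. F1 is coupled with 13 (CrCl2, cat. NiCl2, DMF, rt) to the allylic alcohol as a mixture of carbinol epimers F2. Dess–Martin oxidation gives the α-methylene ketone F3, and reduction with (R)-Me-CBS/BH3·SMe2 (alkenyl as the large group) should give 20, where the route is rejoined.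

Step 12. Discrimination between the two ring hydroxyls may be incomplete, giving tris-acylation or the wrong ring regioisomer, and Z to E isomerisation of the ester is possible during prolonged heating. The fallback sets out from 20. The side-chain hydroxyl alone is acylated with the same mixed anhydride to give the mono-angelate bis-TES ether F4. Desilylation with TBAF/AcOH gives the mono-angelate ring diol F5. Bu2SnO in refluxing toluene then forms the dibutylstannylene acetal F6, and freshly prepared angeloyl chloride at 0 °C should acylate the equatorial oxygen through tin-acetal activation. This returns to 22.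

Step 2. Activation of the hindered α-ketol may stall, or the oxyphosphonium intermediate may enolise or eliminate instead of being displaced. The fallback sets out from 5. The hydroxyl is converted into the trans α-keto triflate F7 (Tf2O, pyridine, CH2Cl2, −78 °C), which is displaced by cesium benzoate/18-crown-6 in toluene (SN2, inversion; triflate cannot re-attack and scramble the centre). This returns to 6.

**Further compounds**

F1 | step 10 | 4-methylpent-3-enal | CC(C)=CCC=O
F2 | step 10 | 6-methyl-2-[2,3-bis(triethylsilyloxy)-1-methyl-7-oxabicyclo[4.1.0]heptan-4-yl]hepta-1,5-dien-3-ol, mixture of carbinol epimers | C=C(C(CC=C(C)C)O)[C@@H]1C[C@@H]2O[C@]2(C)[C@H](O[Si](CC)(CC)CC)[C@@H]1O[Si](CC)(CC)CC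
F3 | step 10 | 6-methyl-2-[2,3-bis(triethylsilyloxy)-1-methyl-7-oxabicyclo[4.1.0]heptan-4-yl]hepta-1,5-dien-3-one | C=C(C(=O)CC=C(C)C)[C@@H]1C[C@@H]2O[C@]2(C)[C@H](O[Si](CC)(CC)CC)[C@@H]1O[Si](CC)(CC)CC
F4 | step 12 | side-chain mono-angelate of 20 (bis-TES ether) | C=C([C@H](CC=C(C)C)OC(=O)/C(C)=C\C)[C@@H]1C[C@@H]2O[C@]2(C)[C@H](O[Si](CC)(CC)CC)[C@@H]1O[Si](CC)(CC)CC
F5 | step 12 | side-chain mono-angelate ring diol | C=C([C@H](CC=C(C)C)OC(=O)/C(C)=C\C)[C@@H]1C[C@@H]2O[C@]2(C)[C@H](O)[C@@H]1O
F6 | step 12 | 2,3-O-dibutylstannylene acetal of F5 | C=C([C@H](CC=C(C)C)OC(=O)/C(C)=C\C)[C@@H]1C[C@@H]2O[C@]2(C)[C@@H]3O[Sn](CCCC)(CCCC)O[C@H]13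
F7 | step 2 | (1S,6S)-3-methyl-2-oxo-6-(prop-1-en-2-yl)cyclohex-3-en-1-yl triflate (trans) | C=C(C)[C@@H]1CC=C(C)C(=O)[C@H]1OS(=O)(=O)C(F)(F)F
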